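**Strategy**

Everything rests on the C6–CH2 bond that links the cyclohexenone ring to the tiglic acid chain. The key step joins the fully substituted enone 15 and allylic bromide 18 by α'-alkylation at C6, the only sp3 carbon beside the C1 carbonyl, and then re-enolises and protonates the product in the same flask. It exploits the cis-C4/C5 diol, held as an acetonide fused to the ring: carbon and then hydrogen both enter C6 anti to this dioxolane, so installing carbon first and hydrogen last leaves the chain cis to O5 (6R). The precursor 15 comes from bromobenzene cis-dihydrodiol, which supplies C4 and C5, by Stille and Suzuki couplings.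

Key step: step 14

Remark on the chemistry: ring positions are cited with cyclohexenone numbering (C1 = C=O, C2=C3, C4, C5, C6). Compound 1 and the other starting materials are taken as commercial. The first C–C bond formation at C6 is assumed to occur mainly anti to the acetonide, but the outcome of step 14 does not depend on this.

**Route**

Step 1
Reactants: 1 (1S,2S)-3-bromocyclohexa-3,5-diene-1,2-diol
Product: 2 (3aS,7aS)-4-bromo-2,2-dimethyl-3a,7a-dihydro-1,3-benzodioxole
Conditions: 2,2-dimethoxypropane, p-TsOH·H2O (cat.), CH2Cl2, 0 °C → rt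
Reagents that add atoms: 2,2-dimethoxypropane, COC(C)(C)OC
Why: Acid-catalysed transketalisation of the cis-1,2-diol gives the cis-fused dioxolane (acetonide protection) without touching a stereocentre.

Step 2
Reactants: 2 (3aS,7aS)-4-bromo-2,2-dimethyl-3a,7a-dihydro-1,3-benzodioxole
Product: 3 bromohydrin 4,7-dibromo-2,2-dimethyl-3a,4,5,7a-tetrahydro-1,3-benzodioxol-5-ol (5-OH cis, 4-Br trans to the dioxolane oxygens)
Conditions: NBS, DME/H2O, 0 °C
Reagents that add atoms: N-bromosuccinimide, O=C1CCC(=O)N1Br; water, O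
Why: Hydroxybromination, in which Br+ adds to the electron-richer, non-brominated alkene anti to the acetonide and water opens the bromonium ion at the allylic carbon (future C1) from the other face; both new centres are erased in steps 3 and 4.

Step 3
Reactants: 3 bromohydrin
Product: 4 4,7-dibromo-2,2-dimethyl-3a,4-dihydro-1,3-benzodioxol-5(7aH)-one (4-Br trans to the dioxolane)
Conditions: Dess–Martin periodinane, CH2Cl2, 0 °C → rt
Reagents that add atoms: none
Why: Dess–Martin oxidation of the secondary allylic alcohol gives the enone under neutral conditions that spare the acetonide and both C–Br bonds.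

Step 4
Reactants: 4 α,β'-dibromo enone
Product: 5 (4S,5S)-3-bromo-4,5-(isopropylidenedioxy)cyclohex-2-en-1-one
Conditions: Ru(bpy)3Cl2 (1 mol%), Hantzsch ester, iPr2NEt, DMF, blue LEDs, rt
Reagents that add atoms: none
Why: Visible-light photoredox reductive dehalogenation cleaves only the activated α-keto C–Br bond, and the C6 radical takes H from the Hantzsch ester, so no enolate forms (no β-elimination of O5) and the vinylic bromide remains.

Step 5
Reactants: 5 (4S,5S)-3-bromo-4,5-(isopropylidenedioxy)cyclohex-2-en-1-one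
Product: 6 (4R,5S)-3-(hydroxymethyl)-4,5-(isopropylidenedioxy)cyclohex-2-en-1-one
Conditions: Bu3SnCH2OH, Pd(PPh3)4 (5 mol%), 1,4-dioxane, 90 °C
Reagents that add atoms: (tributylstannyl)methanol, CCCC[Sn](CCCC)(CCCC)CO
Why: Stille (Kosugi–Migita) hydroxymethylation, in which the β-bromo enone behaves as a vinylogous acyl bromide toward Pd(0) and the CH2OH group is transferred from tin.

Step 6
Reactants: 6 (4R,5S)-3-(hydroxymethyl)-4,5-(isopropylidenedioxy)cyclohex-2-en-1-one
Product: 7 (4R,5S)-3-[(tert-butyldimethylsilyloxy)methyl]-4,5-(isopropylidenedioxy)cyclohex-2-en-1-one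
Conditions: TBSCl, imidazole, CH2Cl2, 0 °C → rt
Reagents that add atoms: tert-butyldimethylsilyl chloride, CC(C)(C)[Si](C)(C)Cl
Why: Standard silylation of the primary allylic alcohol (Corey conditions).

Step 7
Reactants: 7 silyl ether enone
Product: 8 (4R,5S)-3-[(tert-butyldimethylsilyloxy)methyl]-2-iodo-4,5-(isopropylidenedioxy)cyclohex-2-en-1-one
Conditions: I2, DMAP (cat.), pyridine/CH2Cl2 (1:1), rt → 40 °C
Reagents that add atoms: iodine, II
Why: Johnson α-iodination of the enone (conjugate addition of the amine, iodination of the enolate, elimination) should give the 2-iodoenone, with DMAP and mild warming compensating for the β,β-disubstitution.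

Step 8
Reactants: 9 (R)-propylene oxide; 10 but-3-en-1-ylmagnesium bromide
Product: 11 (R)-hept-6-en-2-ol
Conditions: CuI (10 mol%), THF, −30 → 0 °C; then sat. aq NH4Cl
Reagents that add atoms: none
Why: Copper-catalysed Grignard opening of the epoxide at its unsubstituted CH2 carbon leaves the (R) carbinol centre untouched.

Step 9
Reactants: 11 (R)-hept-6-en-2-ol
Product: 12 (R)-tert-butyl(hept-6-en-2-yloxy)dimethylsilane
Conditions: TBSCl, imidazole, DMF, rt
Reagents that add atoms: tert-butyldimethylsilyl chloride, CC(C)(C)[Si](C)(C)Cl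
Why: Standard silylation of the secondary alcohol.

Step 10
Reactants: 12 (R)-tert-butyl(hept-6-en-2-yloxy)dimethylsilane; 13 vinylboronic acid pinacol ester
Product: 14 (R,E)-alkenylboronate, 2-[(1E,6R)-6-(tert-butyldimethylsilyloxy)hept-1-en-1-yl]-4,4,5,5-tetramethyl-1,3,2-dioxaborolane
Conditions: Grubbs II (3 mol%), CH2Cl2, 40 °C
Reagents that add atoms: none
Why: Olefin cross-metathesis of the terminal alkene with vinyl-Bpin should give the (E)-alkenylboronate with loss of ethene.

Step 11
Reactants: 8 iodoenone; 14 (R,E)-alkenylboronate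
Product: 15 (4R,5S)-2-[(1E,6R)-6-(tert-butyldimethylsilyloxy)hept-1-en-1-yl]-3-[(tert-butyldimethylsilyloxy)methyl]-4,5-(isopropylidenedioxy)cyclohex-2-en-1-one
Conditions: PdCl2(PhCN)2 (5 mol%), AsPh3 (10 mol%), Ag2O, THF/H2O (8:1), rt
Reagents that add atoms: none
Why: Suzuki–Miyaura coupling under the Ag2O/AsPh3 conditions developed for 2-iodoenones retains the (E) geometry and avoids a strong soluble base, so the base-sensitive β-alkoxy ketone should survive.

Step 12
Reactants: 16 tiglic acid, (E)-2-methylbut-2-enoic acid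
Product: 17 tert-butyl tiglate
Conditions: isobutene, H2SO4 (cat.), CH2Cl2, sealed vessel, rt
Reagents that add atoms: 2-methylpropene, CC(C)=C
Why: Acid-catalysed addition of the carboxylic acid to isobutene gives the tert-butyl ester.

Step 13
Reactants: 17 tert-butyl tiglate
Product: 18 tert-butyl (E)-4-bromo-2-methylbut-2-enoate
Conditions: NBS, AIBN (cat.), PhCF3, 80 °C
Reagents that add atoms: N-bromosuccinimide, O=C1CCC(=O)N1Br
Why: Wohl–Ziegler allylic bromination at the γ-methyl group should give the (E)-4-bromo ester as main isomer, the (Z) and 2-(bromomethyl) isomers being removed by chromatography.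

Step 14
Reactants: 15 protected dienone; 18 tert-butyl (E)-4-bromo-2-methylbut-2-enoate
Product: 22 tert-butyl ester of acetonide/bis-TBS-protected pestallic acid I (4R,5S,6R), via lithium dienolate 19 (not isolated), via C6-epimeric ketone 20 (not isolated), via lithium enolate 21 (not isolated)
Conditions: LiHMDS (1.05 equiv), THF, −78 °C; 18 (1.0 equiv), DMPU, −78 → −40 °C; LiHMDS (1.3 equiv), −78 → −40 °C; AcOH in THF, −78 °C
Reagents that add atoms: none
Why: LiHMDS removes one of the two C6 protons (kinetic α'-deprotonation; C2 has no H) to give the cross-conjugated lithium dienolate 19, which displaces bromide from the primary allylic carbon of 18 in an SN2 reaction, the classical α'-alkylation of an enone enolate with a 4-bromotiglate. No ring is closed. The electrophile should approach C6 on the convex face, anti to the cis-fused dioxolane, so the first-formed ketone 20 carries the chain trans to O5; this selectivity does not matter, because the second portion of LiHMDS removes the one remaining C6 proton and takes either epimer to the same tetrasubstituted enolate 21. Kinetic C-protonation of 21 by acetic acid at −78 °C (Zimmerman-type kinetic protonation to the less stable epimer) should again occur anti to the dioxolane, which places H trans and the side chain cis to O5 and sets C6 as R under control of the C4/C5 acetonide. The step needs α' rather than γ deprotonation and C6–H rather than ester γ-H deprotonation (amide base at low temperature, HMDS being too weak for the enoate), SN2 rather than Michael attack on 18 (primary bromide, α-methyl group), and survival of the β-oxygen at C5 (lithium counter-ion, −40 °C or below).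

Step 15
Reactants: 22 fully protected tert-butyl ester
Product: 23 pestallic acid I
Conditions: TFA/H2O (9:1), 0 °C → rt; evaporation; reversed-phase chromatography
Reagents that add atoms: none
Why: Aqueous TFA hydrolyses the acetonide and both silyl ethers and cleaves the tert-butyl ester (AAL1) in one global acidic deprotection of the kind used for acetonide-protected polyhydroxycyclohexenones, and the absence of base protects the C6 centre next to the ketone.

**Compound list**

1 | (1S,2S)-3-bromocyclohexa-3,5-diene-1,2-diol | C1=CC=C(Br)[C@@H](O)[C@H]1O | starting material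
2 | (3aS,7aS)-4-bromo-2,2-dimethyl-3a,7a-dihydro-1,3-benzodioxole | C1=CC=C(Br)[C@@H](OC(C)(C)O2)[C@H]12 | intermediate
3 | 4,7-dibromo-2,2-dimethyl-3a,4,5,7a-tetrahydro-1,3-benzodioxol-5-ol, 5-OH cis and 4-Br trans to the dioxolane | Br[C@@H]1[C@@H](O)C=C(Br)[C@@H](OC(C)(C)O2)[C@H]12 | intermediate
4 | 4,7-dibromo-2,2-dimethyl-3a,4-dihydro-1,3-benzodioxol-5(7aH)-one, 4-Br trans to the dioxolane | Br[C@@H]1C(=O)C=C(Br)[C@@H](OC(C)(C)O2)[C@H]12 | intermediate
5 | (4S,5S)-3-bromo-4,5-(isopropylidenedioxy)cyclohex-2-en-1-one | C1C(=O)C=C(Br)[C@@H](OC(C)(C)O2)[C@H]12 | intermediate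
6 | (4R,5S)-3-(hydroxymethyl)-4,5-(isopropylidenedioxy)cyclohex-2-en-1-one | C1C(=O)C=C(CO)[C@@H](OC(C)(C)O2)[C@H]12 | intermediate
7 | (4R,5S)-3-[(tert-butyldimethylsilyloxy)methyl]-4,5-(isopropylidenedioxy)cyclohex-2-en-1-one | C1C(=O)C=C(CO[Si](C)(C)C(C)(C)C)[C@@H](OC(C)(C)O2)[C@H]12 | intermediate
8 | (4R,5S)-3-[(tert-butyldimethylsilyloxy)methyl]-2-iodo-4,5-(isopropylidenedioxy)cyclohex-2-en-1-one | C1C(=O)C(I)=C(CO[Si](C)(C)C(C)(C)C)[C@@H](OC(C)(C)O2)[C@H]12 | intermediate
9 | (R)-propylene oxide | C[C@@H]1CO1 | starting material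
10 | but-3-en-1-ylmagnesium bromide | C=CCC[Mg]Br | starting material
11 | (R)-hept-6-en-2-ol | C=CCCC[C@@H](C)O | intermediate
12 | (R)-tert-butyl(hept-6-en-2-yloxy)dimethylsilane | C=CCCC[C@@H](C)O[Si](C)(C)C(C)(C)C | intermediate
13 | vinylboronic acid pinacol ester | C=CB1OC(C)(C)C(C)(C)O1 | starting material
14 | 2-[(1E,6R)-6-(tert-butyldimethylsilyloxy)hept-1-en-1-yl]-4,4,5,5-tetramethyl-1,3,2-dioxaborolane | CC1(C)OB(/C=C/CCC[C@@H](C)O[Si](C)(C)C(C)(C)C)OC1(C)C | intermediate
15 | (4R,5S)-2-[(1E,6R)-6-(tert-butyldimethylsilyloxy)hept-1-en-1-yl]-3-[(tert-butyldimethylsilyloxy)methyl]-4,5-(isopropylidenedioxy)cyclohex-2-en-1-one | C1C(=O)C(/C=C/CCC[C@@H](C)O[Si](C)(C)C(C)(C)C)=C(CO[Si](C)(C)C(C)(C)C)[C@@H](OC(C)(C)O2)[C@H]12 | intermediate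
16 | tiglic acid | C/C=C(\C)C(=O)O | starting material
17 | tert-butyl tiglate | C/C=C(\C)C(=O)OC(C)(C)C | intermediate
18 | tert-butyl (E)-4-bromo-2-methylbut-2-enoate | C/C(=C\CBr)C(=O)OC(C)(C)C | intermediate
19 | lithium dienolate of 15 (C1–OLi, C1=C6) | C1=C(O[Li])C(/C=C/CCC[C@@H](C)O[Si](C)(C)C(C)(C)C)=C(CO[Si](C)(C)C(C)(C)C)[C@@H](OC(C)(C)O2)[C@H]12 | intermediate (not isolated)
20 | C6-epimeric alkylated ketone (4R,5S,6S), tiglate chain trans to the acetonide | C/C(=C\C[C@@H]1C(=O)C(/C=C/CCC[C@@H](C)O[Si](C)(C)C(C)(C)C)=C(CO[Si](C)(C)C(C)(C)C)[C@@H](OC(C)(C)O2)[C@H]12)C(=O)OC(C)(C)C | intermediate (not isolated)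
21 | lithium enolate of 20 (C1–OLi, C1=C6, C6 bearing the chain) | C/C(=C\CC1=C(O[Li])C(/C=C/CCC[C@@H](C)O[Si](C)(C)C(C)(C)C)=C(CO[Si](C)(C)C(C)(C)C)[C@@H](OC(C)(C)O2)[C@H]12)C(=O)OC(C)(C)C | intermediate (not isolated)
22 | tert-butyl (E)-2-methylbut-2-enoate carrying at C4 the (4R,5S,6R)-ring of 15 through C6, chain cis to the acetonide | C/C(=C\C[C@H]1C(=O)C(/C=C/CCC[C@@H](C)O[Si](C)(C)C(C)(C)C)=C(CO[Si](C)(C)C(C)(C)C)[C@@H](OC(C)(C)O2)[C@H]12)C(=O)OC(C)(C)C | intermediate
23 | pestallic acid I, (2E)-4-[(1R,5R,6S)-5,6-dihydroxy-3-[(1E,6R)-6-hydroxyhept-1-en-1-yl]-4-(hydroxymethyl)-2-oxocyclohex-3-en-1-yl]-2-methylbut-2-enoic acid | C/C(=C\C[C@H]1C(=O)C(/C=C/CCC[C@@H](C)O)=C(CO)[C@@H](O)[C@H]1O)C(=O)O | target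

**Count and risks**

Total steps: 15. Longest linear sequence: 10 (steps 1–7, 11, 14, 15).

Steps most likely to fail:

1. Step 14. The lithium enolates 19 and 21 may expel the C5 oxygen (β-elimination followed by aromatisation), or re-enolisation of 20 may be incomplete so that both C6 epimers are recovered. Fallback, from 15 back to 22: soft enolisation of 15 (TMSOTf, Et3N, CH2Cl2, −78 °C) gives the 2-silyloxydiene F1 without a free enolate. Bromide 18 is converted with MeOH, CO2, Cs2CO3 and Bu4NI in DMF into the allylic methyl carbonate F2. Neutral Tsuji–Trost allylation of F1 with F2 (Pd2(dba)3·CHCl3, dppe, THF, 60 °C) should give ketone 20, which is isolated. A second soft enolisation gives the tetrasubstituted silyl enol ether F3, and buffered protodesilylation (TBAF/AcOH, THF, −78 °C) should deliver the proton anti to the acetonide and return to the route at 22.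

2. Step 15. The long exposure to strong acid that the tert-butyl ester needs may enolise the ketone (epimerisation at C6) or dehydrate the β-hydroxy ketone. Fallback, from 15 to 23: 15 is alkylated as in the first half of step 14 with commercial methyl (E)-4-bromo-2-methylbut-2-enoate F4, and the C6-epimeric methyl ester F5 is isolated. The ester is cleaved with Me3SnOH (1,2-dichloroethane, 70 °C) to the C6-epimeric acid F6; epimerisation is of no consequence here because C6 is reset afterwards. Dianion formation (LiHMDS, 2.5 equiv, THF, −78 → −40 °C) and kinetic protonation (AcOH, −78 °C) should give the (6R) acid F7. Brief mild acid (Dowex 50W-X8 H+ form, MeOH/H2O, rt) then removes acetonide and silyl ethers and reaches 23.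

3. Step 5. Transfer of the sp3 CH2OH group from tin may be slow, so that butyl transfer and protodebromination compete. Fallback, from 5 to 6: Stille-type reductive carbonylation of 5 (CO 1 atm, Bu3SnH added slowly, Pd(PPh3)4, toluene, 50 °C) gives the enal F8, and chemoselective reduction of the aldehyde beside the ring ketone with NaBH(OAc)3 (benzene, rt) returns to the route at 6.

Further compounds
F1 | step 14 | 2-(trimethylsilyloxy)diene from 15 (C1–OTMS, C1=C6) | C1=C(O[Si](C)(C)C)C(/C=C/CCC[C@@H](C)O[Si](C)(C)C(C)(C)C)=C(CO[Si](C)(C)C(C)(C)C)[C@@H](OC(C)(C)O2)[C@H]12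
F2 | step 14 | tert-butyl (E)-4-[(methoxycarbonyl)oxy]-2-methylbut-2-enoate | C/C(=C\COC(=O)OC)C(=O)OC(C)(C)C
F3 | step 14 | trimethylsilyl enol ether of 20 (C1–OTMS, C1=C6) | C/C(=C\CC1=C(O[Si](C)(C)C)C(/C=C/CCC[C@@H](C)O[Si](C)(C)C(C)(C)C)=C(CO[Si](C)(C)C(C)(C)C)[C@@H](OC(C)(C)O2)[C@H]12)C(=O)OC(C)(C)C
F4 | step 15 | methyl (E)-4-bromo-2-methylbut-2-enoate | C/C(=C\CBr)C(=O)OC
F5 | step 15 | methyl ester analogue of 20 (4R,5S,6S) | C/C(=C\C[C@@H]1C(=O)C(/C=C/CCC[C@@H](C)O[Si](C)(C)C(C)(C)C)=C(CO[Si](C)(C)C(C)(C)C)[C@@H](OC(C)(C)O2)[C@H]12)C(=O)OC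
F6 | step 15 | C6-epimeric protected acid (4R,5S,6S) | C/C(=C\C[C@@H]1C(=O)C(/C=C/CCC[C@@H](C)O[Si](C)(C)C(C)(C)C)=C(CO[Si](C)(C)C(C)(C)C)[C@@H](OC(C)(C)O2)[C@H]12)C(=O)O
F7 | step 15 | protected acid (4R,5S,6R) | C/C(=C\C[C@H]1C(=O)C(/C=C/CCC[C@@H](C)O[Si](C)(C)C(C)(C)C)=C(CO[Si](C)(C)C(C)(C)C)[C@@H](OC(C)(C)O2)[C@H]12)C(=O)O
F8 | step 5 | 3-formyl-4,5-(isopropylidenedioxy)cyclohex-2-en-1-one, ring centres as in 5 | C1C(=O)C=C(C=O)[C@@H](OC(C)(C)O2)[C@H]12
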